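**Retrosynthetic overview**

1. The target, a (3R)-isoflavanone, comes from its bis-MOM ether; C3 is set late by transfer hydrogenation with dynamic kinetic resolution of the racemic ketone (cis-3R,4R alcohol), followed by re-oxidation.
2. Ring C is cut at O1–C8a and C4–C4a (and at O1–C2): an aryne of ring A (C4a≡C8a) inserts into the C(acyl)–O bond of a 2-arylacrylic acid carrying ring B, and the phenoxide so formed closes ring C by oxa-Michael addition, all in one operation.
3. Enabling feature: O1 and the C4 carbonyl sit on the adjacent ring-A carbons C8a and C4a (an o-hydroxyaryl ketone), and C2 is β to that carbonyl, so O1, C4, C3 and C2 are the carboxylate O, acyl C, α-C and β-CH2 of an acrylic acid.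
4. A temporary chlorine at C5 turns the aryne into a 3-haloaryne and so fixes which aryne carbon takes oxygen; Pd/formate removes it directly after the key step.
5. Order of ring formation: rings A and B are bought as benzenes and dressed separately (ring A: hydroquinone to an o-silylaryl triflate; ring B: an arylacetate to the 2-arylacrylic acid); ring C is the only ring made, in step 12.

Key step: step 12

Remark: C3 of the target is R (CIP order C4 > C2 > aryl > H); chromanone numbering (O1, C2–C4, C4a, C5–C8, C8a) is used for ring-A atoms throughout; methyl 2-(3-bromo-4-hydroxyphenyl)acetate is taken as a catalogue compound.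

**Route**

Step 1
Reactants: 1 hydroquinone
Product: 2 4-(methoxymethoxy)phenol
Conditions: MOMCl (1.0 equiv), i-Pr2NEt, THF, 0 °C to rt; hydroquinone in threefold excess
Reagents that add atoms: chloromethyl methyl ether (MOMCl), COCCl
Why: O-alkylation of a phenol with an α-chloro ether (MOM acetal formation), run on excess diol so that the mono-ether should dominate and unreacted hydroquinone is washed out with water.

Step 2
Reactants: 2 4-(methoxymethoxy)phenol
Product: 3 2-chloro-4-(methoxymethoxy)phenol
Conditions: NCS (1.0 equiv), i-Pr2NH (10 mol%), CH2Cl2, 0 °C to rt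
Reagents that add atoms: N-chlorosuccinimide, O=C1CCC(=O)N1Cl
Why: Amine-catalysed electrophilic aromatic chlorination in which the free OH is the stronger activator and its para position is blocked, so chlorine should enter ortho to OH while the acetal sees no strong acid.

Step 3
Reactants: 3 2-chloro-4-(methoxymethoxy)phenol
Product: 4 2-bromo-6-chloro-4-(methoxymethoxy)phenol
Conditions: NBS (1.05 equiv), i-Pr2NH (10 mol%), CH2Cl2, 0 °C
Reagents that add atoms: N-bromosuccinimide, O=C1CCC(=O)N1Br
Why: Electrophilic aromatic bromination at the one remaining position ortho to the free OH, which places the future silyl site (C8a) opposite the chlorine (C5).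

Step 4
Reactants: 4 2-bromo-6-chloro-4-(methoxymethoxy)phenol
Product: 8 tert-butyl[2-chloro-4-(methoxymethoxy)-6-(trimethylsilyl)phenoxy]dimethylsilane, via aryl trimethylsilyl ether 5 (not isolated), via aryllithium 6 (not isolated), via lithium phenoxide 7 (not isolated)
Conditions: HMDS, THF, 70 °C, then evaporation; n-BuLi, THF, −78 °C to rt; TBSOTf, −78 °C to rt
Reagents that add atoms: hexamethyldisilazane, C[Si](C)(C)N[Si](C)(C)C; tert-butyldimethylsilyl trifluoromethanesulfonate, CC(C)(C)[Si](C)(C)OS(=O)(=O)C(F)(F)F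
Why: O-silylation, chemoselective bromine–lithium exchange (C–Cl untouched at −78 °C) and retro-Brook 1,3 O→C silyl migration should put SiMe3 exactly where bromine stood, and the freed phenoxide is capped in the same flask as a base-stable TBS ether.

Step 5
Reactants: 8 tert-butyl[2-chloro-4-(methoxymethoxy)-6-(trimethylsilyl)phenoxy]dimethylsilane
Product: 11 tert-butyl[2-chloro-4-(methoxymethoxy)-3-(3-methylbut-2-en-1-yl)-6-(trimethylsilyl)phenoxy]dimethylsilane, via aryllithium 9 (not isolated), via arylcopper 10 (not isolated)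
Conditions: s-BuLi, TMEDA, THF, −78 °C; CuBr·SMe2, −78 °C; prenyl bromide, −78 °C to 0 °C
Reagents that add atoms: 1-bromo-3-methylbut-2-ene (prenyl bromide), CC(C)=CCBr
Why: Directed ortho-metalation at the only ring hydrogen flanked by two directing groups (Cl and OMOM, the other hydrogen being shielded by SiMe3), then copper-mediated SN2 allylation, which with prenyl bromide should favour the unbranched C–C bond.

Step 6
Reactants: 11 tert-butyl[2-chloro-4-(methoxymethoxy)-3-(3-methylbut-2-en-1-yl)-6-(trimethylsilyl)phenoxy]dimethylsilane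
Product: 12 2-chloro-4-(methoxymethoxy)-3-(3-methylbut-2-en-1-yl)-6-(trimethylsilyl)phenol
Conditions: TBAF (1.1 equiv), AcOH (1.1 equiv), THF, 0 °C
Reagents that add atoms: none
Why: Buffered fluoride cleavage of the aryl silyl ether, in which the Si–O bond should be far more labile than the unactivated aryl C–SiMe3 bond.

Step 7
Reactants: 12 2-chloro-4-(methoxymethoxy)-3-(3-methylbut-2-en-1-yl)-6-(trimethylsilyl)phenol
Product: 13 2-chloro-4-(methoxymethoxy)-3-(3-methylbut-2-en-1-yl)-6-(trimethylsilyl)phenyl trifluoromethanesulfonate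
Conditions: Tf2O, pyridine, CH2Cl2, 0 °C
Reagents that add atoms: trifluoromethanesulfonic anhydride, O=S(=O)(OS(=O)(=O)C(F)(F)F)C(F)(F)F
Why: O-triflation of the phenol completes the o-silylaryl triflate, the standard fluoride-triggered aryne precursor, with pyridine buffering the acid so that the MOM and prenyl groups should survive.

Step 8
Reactants: 14 methyl 2-(3-bromo-4-hydroxyphenyl)acetate
Product: 15 methyl 2-[3-bromo-4-(methoxymethoxy)phenyl]acetate
Conditions: MOMCl, i-Pr2NEt, CH2Cl2, 0 °C to rt
Reagents that add atoms: chloromethyl methyl ether (MOMCl), COCCl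
Why: MOM protection (O-alkylation of the phenol) gives a fluoride-stable ether that keeps this phenol from adding to the aryne later.

Step 9
Reactants: 15 methyl 2-[3-bromo-4-(methoxymethoxy)phenyl]acetate
Product: 16 methyl 2-[4-(methoxymethoxy)-3-(3-methylbut-2-en-1-yl)phenyl]acetate
Conditions: tributyl(3-methylbut-2-en-1-yl)stannane, Pd(PPh3)4 (5 mol%), DMF, 100 °C
Reagents that add atoms: tributyl(3-methylbut-2-en-1-yl)stannane, CCCC[Sn](CCCC)(CCCC)CC=C(C)C
Why: Stille coupling of the aryl bromide with the prenylstannane, where reductive elimination at the less substituted allyl terminus should give the linear prenyl arene.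

Step 10
Reactants: 16 methyl 2-[4-(methoxymethoxy)-3-(3-methylbut-2-en-1-yl)phenyl]acetate
Product: 18 methyl 2-[4-(methoxymethoxy)-3-(3-methylbut-2-en-1-yl)phenyl]prop-2-enoate, via aldol adduct 17 (not isolated)
Conditions: (CH2O)n, K2CO3, n-Bu4NI (cat.), toluene, 80 °C
Reagents that add atoms: paraformaldehyde (formaldehyde), C=O
Why: Aldol addition of the arylacetate enolate to formaldehyde followed by E1cB dehydration (α-methylenation) is the standard access to 2-arylacrylates.

Step 11
Reactants: 18 methyl 2-[4-(methoxymethoxy)-3-(3-methylbut-2-en-1-yl)phenyl]prop-2-enoate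
Product: 19 2-[4-(methoxymethoxy)-3-(3-methylbut-2-en-1-yl)phenyl]prop-2-enoic acid
Conditions: LiOH, THF/H2O, 0 °C to rt; then 1 M HCl to pH 4 at 0 °C
Reagents that add atoms: lithium hydroxide, [Li+].[OH-]
Why: Saponification of the methyl ester at low temperature, where acyl attack by hydroxide should outrun conjugate addition and the brief cold acidification spares the MOM ether.

Step 12
Reactants: 13 2-chloro-4-(methoxymethoxy)-3-(3-methylbut-2-en-1-yl)-6-(trimethylsilyl)phenyl trifluoromethanesulfonate; 19 2-[4-(methoxymethoxy)-3-(3-methylbut-2-en-1-yl)phenyl]prop-2-enoic acid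
Product: 23 rac-5-chloro-7-(methoxymethoxy)-3-[4-(methoxymethoxy)-3-(3-methylbut-2-en-1-yl)phenyl]-6-(3-methylbut-2-en-1-yl)chroman-4-one, via aryne 20 (not isolated), via aryl anion 21 (not isolated), via ketophenoxide 22 (not isolated)
Conditions: CsF (4 equiv), THF, 125 °C, sealed tube; 13 in 1.5-fold excess
Reagents that add atoms: none
Why: Fluoride strips the silyl group of 13 and expels triflate to give the 3-chloroaryne 20; the cesium carboxylate of 19 adds through oxygen to C8a, the aryne carbon remote from chlorine, and the C4a anion 21 attacks its own ester carbonyl (4-exo-trig, a transient four-membered alkoxide) and reopens to ketophenoxide 22, so that the aryne has inserted into the C(acyl)–O bond and both the O1–C8a and the C4–C4a bonds are made. The closest known reaction type is the fluoride-induced C–O σ-insertion of arynes into carboxylic acids, which gives o-hydroxyaryl ketones and, with acrylic acids, 4-chromanones. Ring C then closes by 6-endo-trig oxa-Michael addition of the C8a phenoxide to the methylene terminus of the 1-arylvinyl ketone, the same closure that follows methylenation of 2'-hydroxydeoxybenzoins. C3 becomes a stereocentre only in the final, unselective enolate protonation, so 23 is racemic by design and C3 is set in step 14. The step needs carboxylate attack at C8a and acyl transfer faster than protonation or chloride loss from 21: the C5 chlorine (inductive stabilisation of the C4a anion and aryne distortion, the usual behaviour of 3-haloarynes) together with the unhindered C8 side should secure the first, and the hot aprotic medium with the ester carbonyl held next to the carbanion should secure the second.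

Step 13
Reactants: 23 rac-5-chloro-7-(methoxymethoxy)-3-[4-(methoxymethoxy)-3-(3-methylbut-2-en-1-yl)phenyl]-6-(3-methylbut-2-en-1-yl)chroman-4-one
Product: 24 rac-7-(methoxymethoxy)-3-[4-(methoxymethoxy)-3-(3-methylbut-2-en-1-yl)phenyl]-6-(3-methylbut-2-en-1-yl)chroman-4-one
Conditions: Pd(OAc)2 (5 mol%), XPhos (10 mol%), HCO2Na (3 equiv), DMF, 80 °C
Reagents that add atoms: none
Why: Palladium-catalysed transfer hydrodehalogenation, in which the C5–Cl bond activated by the ortho ketone undergoes oxidative addition and formate delivers hydride with loss of CO2, should replace the temporary directing group by hydrogen without reducing the trisubstituted alkenes.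

Step 14
Reactants: 24 rac-7-(methoxymethoxy)-3-[4-(methoxymethoxy)-3-(3-methylbut-2-en-1-yl)phenyl]-6-(3-methylbut-2-en-1-yl)chroman-4-one
Product: 25 (3R,4R)-7-(methoxymethoxy)-3-[4-(methoxymethoxy)-3-(3-methylbut-2-en-1-yl)phenyl]-6-(3-methylbut-2-en-1-yl)chroman-4-ol
Conditions: RuCl(p-cymene)[(R,R)-TsDPEN] (2 mol%), HCO2H/Et3N (5:2), EtOAc, 40 °C
Reagents that add atoms: none
Why: Noyori-type asymmetric transfer hydrogenation with dynamic kinetic resolution, in which Et3N racemises C3 through the enol faster than reduction, the (R,R) catalyst should set C4 as R by analogy with 4-chromanone, and hydride delivery anti to the C3 aryl group gives the cis alcohol and thereby fixes C3 as R.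

Step 15
Reactants: 25 (3R,4R)-7-(methoxymethoxy)-3-[4-(methoxymethoxy)-3-(3-methylbut-2-en-1-yl)phenyl]-6-(3-methylbut-2-en-1-yl)chroman-4-ol
Product: 26 (3R)-7-(methoxymethoxy)-3-[4-(methoxymethoxy)-3-(3-methylbut-2-en-1-yl)phenyl]-6-(3-methylbut-2-en-1-yl)chroman-4-one
Conditions: Dess–Martin periodinane, CH2Cl2, 0 °C to rt
Reagents that add atoms: none
Why: Dess–Martin oxidation under non-basic conditions removes the C4 stereocentre while the enolisable C3 centre set in step 14 should be retained.

Step 16
Reactants: 26 (3R)-7-(methoxymethoxy)-3-[4-(methoxymethoxy)-3-(3-methylbut-2-en-1-yl)phenyl]-6-(3-methylbut-2-en-1-yl)chroman-4-one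
Product: 27 (3R)-7-hydroxy-3-[4-hydroxy-3-(3-methylbut-2-en-1-yl)phenyl]-6-(3-methylbut-2-en-1-yl)chroman-4-one (CNP0292419.2)
Conditions: 3 M HCl (aq.), MeOH/THF, rt to 40 °C, stopped at full conversion
Reagents that add atoms: none
Why: Acid-catalysed transacetalisation of both MOM ethers to methanol under mild conditions, chosen to stay below the threshold for acid-catalysed enolisation at C3 and for addition of the phenols to the neighbouring prenyl double bonds.

**Compound list**

1 | hydroquinone | Oc1ccc(O)cc1 | starting material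
2 | 4-(methoxymethoxy)phenol | COCOc1ccc(O)cc1 | intermediate
3 | 2-chloro-4-(methoxymethoxy)phenol | COCOc1ccc(O)c(Cl)c1 | intermediate
4 | 2-bromo-6-chloro-4-(methoxymethoxy)phenol | COCOc1cc(Cl)c(O)c(Br)c1 | intermediate
5 | [2-bromo-6-chloro-4-(methoxymethoxy)phenoxy]trimethylsilane | COCOc1cc(Cl)c(O[Si](C)(C)C)c(Br)c1 | intermediate (not isolated)
6 | {3-chloro-5-(methoxymethoxy)-2-[(trimethylsilyl)oxy]phenyl}lithium | COCOc1cc(Cl)c(O[Si](C)(C)C)c([Li])c1 | intermediate (not isolated)
7 | lithium 2-chloro-4-(methoxymethoxy)-6-(trimethylsilyl)phenoxide | COCOc1cc(Cl)c([O-])c([Si](C)(C)C)c1.[Li+] | intermediate (not isolated)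
8 | tert-butyl[2-chloro-4-(methoxymethoxy)-6-(trimethylsilyl)phenoxy]dimethylsilane | COCOc1cc(Cl)c(O[Si](C)(C)C(C)(C)C)c([Si](C)(C)C)c1 | intermediate
9 | {3-[(tert-butyldimethylsilyl)oxy]-2-chloro-6-(methoxymethoxy)-4-(trimethylsilyl)phenyl}lithium | COCOc1cc([Si](C)(C)C)c(O[Si](C)(C)C(C)(C)C)c(Cl)c1[Li] | intermediate (not isolated)
10 | {3-[(tert-butyldimethylsilyl)oxy]-2-chloro-6-(methoxymethoxy)-4-(trimethylsilyl)phenyl}copper | COCOc1cc([Si](C)(C)C)c(O[Si](C)(C)C(C)(C)C)c(Cl)c1[Cu] | intermediate (not isolated)
11 | tert-butyl[2-chloro-4-(methoxymethoxy)-3-(3-methylbut-2-en-1-yl)-6-(trimethylsilyl)phenoxy]dimethylsilane | COCOc1cc([Si](C)(C)C)c(O[Si](C)(C)C(C)(C)C)c(Cl)c1CC=C(C)C | intermediate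
12 | 2-chloro-4-(methoxymethoxy)-3-(3-methylbut-2-en-1-yl)-6-(trimethylsilyl)phenol | COCOc1cc([Si](C)(C)C)c(O)c(Cl)c1CC=C(C)C | intermediate
13 | 2-chloro-4-(methoxymethoxy)-3-(3-methylbut-2-en-1-yl)-6-(trimethylsilyl)phenyl trifluoromethanesulfonate | COCOc1cc([Si](C)(C)C)c(OS(=O)(=O)C(F)(F)F)c(Cl)c1CC=C(C)C | intermediate
14 | methyl 2-(3-bromo-4-hydroxyphenyl)acetate | COC(=O)Cc1ccc(O)c(Br)c1 | starting material
15 | methyl 2-[3-bromo-4-(methoxymethoxy)phenyl]acetate | COC(=O)Cc1ccc(OCOC)c(Br)c1 | intermediate
16 | methyl 2-[4-(methoxymethoxy)-3-(3-methylbut-2-en-1-yl)phenyl]acetate | COC(=O)Cc1ccc(OCOC)c(CC=C(C)C)c1 | intermediate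
17 | methyl 3-hydroxy-2-[4-(methoxymethoxy)-3-(3-methylbut-2-en-1-yl)phenyl]propanoate (racemic) | COC(=O)C(CO)c1ccc(OCOC)c(CC=C(C)C)c1 | intermediate (not isolated)
18 | methyl 2-[4-(methoxymethoxy)-3-(3-methylbut-2-en-1-yl)phenyl]prop-2-enoate | C=C(C(=O)OC)c1ccc(OCOC)c(CC=C(C)C)c1 | intermediate
19 | 2-[4-(methoxymethoxy)-3-(3-methylbut-2-en-1-yl)phenyl]prop-2-enoic acid | C=C(C(=O)O)c1ccc(OCOC)c(CC=C(C)C)c1 | intermediate
20 | 3-chloro-5-(methoxymethoxy)-4-(3-methylbut-2-en-1-yl)-1,2-didehydrobenzene (aryne) | COCOC1=CC#CC(Cl)=C1CC=C(C)C | intermediate (not isolated)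
21 | cesium salt of the C2 carbanion of 3-chloro-5-(methoxymethoxy)-4-(3-methylbut-2-en-1-yl)phenyl 2-[4-(methoxymethoxy)-3-(3-methylbut-2-en-1-yl)phenyl]prop-2-enoate | C=C(C(=O)Oc1cc(OCOC)c(CC=C(C)C)c(Cl)[c-]1)c1ccc(OCOC)c(CC=C(C)C)c1.[Cs+] | intermediate (not isolated)
22 | cesium 3-chloro-5-(methoxymethoxy)-4-(3-methylbut-2-en-1-yl)-2-{2-[4-(methoxymethoxy)-3-(3-methylbut-2-en-1-yl)phenyl]prop-2-enoyl}phenoxide | C=C(C(=O)c1c([O-])cc(OCOC)c(CC=C(C)C)c1Cl)c1ccc(OCOC)c(CC=C(C)C)c1.[Cs+] | intermediate (not isolated)
23 | rac-5-chloro-7-(methoxymethoxy)-3-[4-(methoxymethoxy)-3-(3-methylbut-2-en-1-yl)phenyl]-6-(3-methylbut-2-en-1-yl)chroman-4-one | CC(C)=CCc1cc(C2COc3cc(OCOC)c(CC=C(C)C)c(Cl)c3C2=O)ccc1OCOC | intermediate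
24 | rac-7-(methoxymethoxy)-3-[4-(methoxymethoxy)-3-(3-methylbut-2-en-1-yl)phenyl]-6-(3-methylbut-2-en-1-yl)chroman-4-one | CC(C)=CCc1cc(C2COc3cc(OCOC)c(CC=C(C)C)cc3C2=O)ccc1OCOC | intermediate
25 | (3R,4R)-7-(methoxymethoxy)-3-[4-(methoxymethoxy)-3-(3-methylbut-2-en-1-yl)phenyl]-6-(3-methylbut-2-en-1-yl)chroman-4-ol (cis) | CC(C)=CCc1cc([C@@H]2COc3cc(OCOC)c(CC=C(C)C)cc3[C@@H]2O)ccc1OCOC | intermediate
26 | (3R)-7-(methoxymethoxy)-3-[4-(methoxymethoxy)-3-(3-methylbut-2-en-1-yl)phenyl]-6-(3-methylbut-2-en-1-yl)chroman-4-one | CC(C)=CCc1cc([C@@H]2COc3cc(OCOC)c(CC=C(C)C)cc3C2=O)ccc1OCOC | intermediate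
27 | (3R)-7-hydroxy-3-[4-hydroxy-3-(3-methylbut-2-en-1-yl)phenyl]-6-(3-methylbut-2-en-1-yl)chroman-4-one | CC(C)=CCc1cc([C@@H]2COc3cc(O)c(CC=C(C)C)cc3C2=O)ccc1O | target

**Step count and risks**

Total step count: 16. Longest linear sequence: 12 steps (steps 1–7, then 12–16).

Steps most likely to fail, riskiest first:

1. Step 12. What may go wrong: the C4a carbanion is protonated by free acid or loses chloride before the acyl shift, and at 125 °C the 2-arylacrylate is drained by fluoride- or carboxylate-initiated conjugate addition and oligomerisation. The fallback sets out from 16 and 13 and comes back at 23; it takes the Michael acceptor out of the insertion. Ester 16 is saponified (LiOH, THF/H2O, then HCl) to 2-[4-(methoxymethoxy)-3-(3-methylbut-2-en-1-yl)phenyl]acetic acid F1. F1 and 13 with CsF in THF at 125 °C undergo the parent aryne C–O insertion of a saturated acid, again steered by the C5 chlorine, to give 1-[2-chloro-6-hydroxy-4-(methoxymethoxy)-3-(3-methylbut-2-en-1-yl)phenyl]-2-[4-(methoxymethoxy)-3-(3-methylbut-2-en-1-yl)phenyl]ethan-1-one F2. F2 with paraformaldehyde and Et2NH in MeOH at reflux is methylenated at the benzylic carbon (Mannich-type) and closes by oxa-Michael addition to 23.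

2. Step 5. What may go wrong: loss of LiCl from the ortho-chloro aryllithium on warming, slow coupling of the crowded arylcopper, and SN2′ attack at the tertiary terminus of prenyl bromide. The fallback sets out from 8 and comes back at 11. The aryllithium from 8 (s-BuLi, TMEDA, THF, −78 °C) is quenched at once with I2 to give tert-butyl[2-chloro-3-iodo-4-(methoxymethoxy)-6-(trimethylsilyl)phenoxy]dimethylsilane F3. The prenyl group is then introduced by Stille coupling of F3 with tributyl(3-methylbut-2-en-1-yl)stannane (Pd(PPh3)4, CuI, DMF, 80 °C) to give 11.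

3. Step 14. What may go wrong: reduction outrunning the enolisation that racemises C3 (incomplete dynamic kinetic resolution), or hydride delivery on the face syn to the aryl group; either lowers the enantiomeric purity carried into 26. The fallback sets out from 24 and comes back at 26, bypassing 25 and step 15; C3 is set by enantioselective protonation instead. Soft enolisation of 24 (TMSOTf, Et3N, CH2Cl2, 0 °C) gives 7-(methoxymethoxy)-3-[4-(methoxymethoxy)-3-(3-methylbut-2-en-1-yl)phenyl]-6-(3-methylbut-2-en-1-yl)-4-[(trimethylsilyl)oxy]-2H-chromene F4. F4 is protonated with phenol as stoichiometric proton source under a chiral BINOL-derived N-triflyl thiophosphoramide catalyst (toluene, rt), the catalyst antipode being chosen to deliver the R ketone 26.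

**Further compounds**

F1 | step 12 | 2-[4-(methoxymethoxy)-3-(3-methylbut-2-en-1-yl)phenyl]acetic acid | CC(C)=CCc1cc(CC(=O)O)ccc1OCOC
F2 | step 12 | 1-[2-chloro-6-hydroxy-4-(methoxymethoxy)-3-(3-methylbut-2-en-1-yl)phenyl]-2-[4-(methoxymethoxy)-3-(3-methylbut-2-en-1-yl)phenyl]ethan-1-one | CC(C)=CCc1cc(CC(=O)c2c(O)cc(OCOC)c(CC=C(C)C)c2Cl)ccc1OCOC
F3 | step 5 | tert-butyl[2-chloro-3-iodo-4-(methoxymethoxy)-6-(trimethylsilyl)phenoxy]dimethylsilane | COCOc1cc([Si](C)(C)C)c(O[Si](C)(C)C(C)(C)C)c(Cl)c1I
F4 | step 14 | 7-(methoxymethoxy)-3-[4-(methoxymethoxy)-3-(3-methylbut-2-en-1-yl)phenyl]-6-(3-methylbut-2-en-1-yl)-4-[(trimethylsilyl)oxy]-2H-chromene | CC(C)=CCc1cc(C2=C(O[Si](C)(C)C)c3cc(CC=C(C)C)c(OCOC)cc3OC2)ccc1OCOC
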